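Assumption: the target has no stereocentre and no configured double bond, so no SMILES string below carries a stereo descriptor. Atoms are numbered O1, C2, C3, C3a, C4–C7, C7a in the benzofuran (ring A is its benzo ring) and C1'–C6' in the aryl ring (ring C).

## The problem

The target 20 is a 2-arylbenzofuran. Ring A carries hydroxyls at C4 and C6 and a 1,1-dimethylallyl group at C7; ring C, bonded through C2–C1', carries hydroxyls at C3' and C5' and prenyl groups at C2' and C6'. With no stereocentre, the whole difficulty is constitutional: three C-allyl groups of two kinds must go to defined carbons of two very electron-rich rings, each of which offers a competing site (C5 on ring A, C4' on ring C). The C2–C1' bond is flanked by both ring C prenyl groups, so the rings are best joined before those groups exist. On ring A the oxygen that becomes O6 must be told apart from those that become O4 and O1, although all three come from a symmetric triol. The ortho-prenylphenols close to chromans and the ortho-(1,1-dimethylallyl)phenol closes to a dihydrobenzofuran under acid, the free polyphenol oxidises in basic air, and hydrogenolysis is excluded by the alkenes. The enabling feature is that every C-allyl group sits ortho to a phenolic oxygen (C7 beside O6, C2' beside O3', C6' beside O5') and is the allyl-inverted isomer of the ether that can be made at that oxygen, which is the pattern an aromatic Claisen shift produces.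

## Retrosynthesis

**Deprotection (20 from 18).** The last disconnection removes three acetyl groups and one silyl group from 18. Esters and a silyl ether are chosen over acetals or benzyl ethers because they come off without acid and without hydrogen. The forward step only needs methanolysis and fluoride to leave three alkenes and a free polyphenol alone.

**Key step (18 from 14).** The bonds C7–C(quaternary), C2'–CH2 and C6'–CH2 are cut together, each back to an allyl ether on the neighbouring oxygen: the O6 prenyl ether and the O3' and O5' 1,1-dimethylallyl ethers of 14.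
- Electrophilic prenylation would not discriminate between C5, C7, C3 and C4' and cannot deliver the quaternary carbon at C7.
- Cross-coupling would need three halogens placed with the same regiochemical problem.
- The sigmatropic route draws each C–C bond from an O-alkylation and inverts the allyl unit as the target requires.

Precursor 14 has no carbon substituent on either ring beyond the biaryl bond. The forward reaction must deliver regiocontrol at C7 against C5 and at C2'/C6' against C4', and the phenols must survive 195 °C. The silyl ether beside C5 and an anhydride trap in the hot stage are built in for those two demands.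

**Furan closure and silylation (14 from 13 from 11).** The O4–Si bond and then the O1–C2 bond are cut. Benzofuranol 13 has a single free hydroxyl, so silylation is unambiguous. Alkynylresorcinol 12, released from diacetate 11, is symmetric: either hydroxyl closes the furan and the other becomes O4–H, so no desymmetrisation is needed anywhere. Silylating before the coupling would have been statistical.

**Ring junction (11 from 10 and 5).** The C3a–C(alkyne) bond is cut by a Sonogashira disconnection into aryl iodide 10 and arylacetylene 5, two halves of similar size. A direct C2–C1' biaryl coupling is the neighbouring cut, but it would not build the furan and would need a preformed benzofuran. The coupling must run at room temperature so that zerovalent palladium does not ionise the tertiary allyl ethers, which is why the iodide is used as its diacetate.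

**Ring C arm (5 from 4, 3, 1 and 2).** The alkyne carbon is removed (aldehyde homologation), the vinyl groups are traced to ethynyl groups (semi-hydrogenation), and the two tertiary O–C bonds are cut to 3,5-dihydroxybenzaldehyde 1 and two molecules of 3-chloro-3-methylbut-1-yne 2, one for each hydroxyl. Tertiary allyl aryl ethers cannot be made by direct displacement. The propargyl route fixes the branched constitution, and the hydrogenation is placed before the arylacetylene exists.

**Ring A arm (10 from 9, 8, 6 and 7).** The acetates, the C–I bond and one O–CH2 bond are cut back to phloroglucinol 6 and 3-methylbut-2-en-1-ol 7. Mono-etherification of the symmetric triol leaves two equivalent hydroxyls, and iodination between them (para to the ether oxygen) keeps that symmetry. The only selectivity questions are mono- against poly-etherification and C2 against C4 iodination.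

## Roads not taken

**Alternative 1:** The C4–C5 bond of ring A would be cut, leading to methyl 2-(4,4-dimethyl-2-oxohex-5-en-3-yl)furan-3-carboxylate A2.
- Forward step: NaH forms the methyl-ketone enolate, which acylates itself on the ester carbonyl. Loss of methoxide and enolisation of the cyclic 1,3-diketone give 7-(2-methylbut-3-en-2-yl)-1-benzofuran-4,6-diol A1.
- Merit: the 1,1-dimethylallyl group is on C7 by construction, so the C5/C7 question of the chosen route does not arise and no high temperature is needed for that group. In this respect it is better.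
- Weak points before the step: A2 holds a quaternary carbon beside a doubly activated methine. That cannot be made by alkylating with a tertiary allyl electrophile and would itself need a sigmatropic detour. The methine is also the most acidic site, so the productive enolate is the minor one.
- Weak points after the step: A1 has no ring C. The aryl group would have to be attached at C2 of an oxidation-prone resorcinol, and if it already carried its prenyl groups the new bond would be doubly ortho-hindered.
- Comparison: the chosen plan sets against the C7 advantage an early, unhindered ring junction and the fact that all three allyl groups come from O-alkylations.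

**Alternative 2:** Both furan bonds to ring A, C3–C3a and O1–C7a, would be cut. The precursors are 1-[3,5-bis(methoxymethoxy)-2,6-bis(3-methylbut-2-en-1-yl)phenyl]ethan-1-one A4 and 1-bromo-2-iodo-3-(methoxymethoxy)-5-{[tri(propan-2-yl)silyl]oxy}benzene A5.
- Forward step: with Pd2(dba)3, Xantphos and Cs2CO3 the ketone enolate is arylated at the C–I carbon and the resulting enolate closes the furan by O-arylation at the C–Br carbon, giving the 4-O-methoxymethyl 6-O-silyl benzofuran A3 with ring C complete.
- Merit: ring C enters with both prenyl groups on fixed positions, so the weakest point of the chosen plan, C2'/C6' against C4', is settled before coupling. Here the alternative is better.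
- Weak points: that certainty is only moved into the synthesis of A4. The O-arylation needs the α-aryl ketone enolate to lie near the plane of a ring twisted by two ortho prenyl groups. A5 needs four different substituents placed on one benzene. A3 still lacks the C7 group, so desilylation, O-prenylation and a Claisen shift would follow anyway. The methoxymethyl groups can only be removed with acid, which cyclises the ortho-allylphenols.
- Comparison: the chosen plan sets against it a shorter sequence, a single thermal operation for all three groups and a non-acidic ending.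

**Alternative 3:** The C1'–C6' bond would be cut, unfolding ring C into 1-[4,6-bis(methoxymethoxy)-7-(2-methylbut-3-en-2-yl)-1-benzofuran-2-yl]-9-methyl-2-(3-methylbut-2-en-1-yl)dec-8-ene-1,3,5-trione A7.
- Forward step: aqueous KOH makes the terminal methylene (future C6') add to the benzofuranyl ketone carbonyl (future C1'). Dehydration and enolisation of the other two carbonyls aromatise ring C to the 4,6-bis(methoxymethyl) ether of the target A6.
- Merit: the folding mirrors polyketide biosynthesis and gives ring C with both prenyl groups and both hydroxyls in place and free, with no regiochemical choice on ring C. This equals or beats the chosen plan on that point.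
- Weak points: the nucleophile is the least acidic of three enolisable positions and the electrophile is the least reactive carbonyl. Hydroxide can cleave the β-diketone units by retro-Claisen reaction, and the enols can close to a 4-pyranone. A7 needs a long linear assembly on a benzofuran whose C7 group must still come from a Claisen shift. The acid deprotection problem of Alternative 2 returns.
- Comparison: the chosen plan sets against it far fewer steps and stable, symmetric intermediates.

Key step: step 10

## Route

Step 1
Reactants: 1 3,5-dihydroxybenzaldehyde; 2 3-chloro-3-methylbut-1-yne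
Product: 3 3,5-bis[(2-methylbut-3-yn-2-yl)oxy]benzaldehyde
Conditions: 2 (2.5 equiv), DBU (2.6 equiv), CuCl2·2H2O (cat.), MeCN, 0 °C to rt
Reagents that add atoms: 3-chloro-3-methylbut-1-yne (second equivalent of 2), CC(C)(Cl)C#C
Why: Copper-catalysed propargylic substitution of the tertiary chloride by a phenoxide is the standard entry to aryl 1,1-dimethylpropargyl ethers and works best on acceptor-substituted phenols such as 1; each of the two hydroxyls consumes one molecule of 2, so a slight excess over two equivalents carries the reaction through the mono-ether to the bis-ether, and the aldehyde is inert.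

Step 2
Reactants: 3 3,5-bis[(2-methylbut-3-yn-2-yl)oxy]benzaldehyde
Product: 4 3,5-bis[(2-methylbut-3-en-2-yl)oxy]benzaldehyde
Conditions: H2 (1 atm), Pd/CaCO3 poisoned with Pb(OAc)2, quinoline, EtOAc, rt
Reagents that add atoms: none
Why: Lindlar semi-hydrogenation stops at the terminal alkenes on the lead-poisoned catalyst and leaves the aldehyde and the aryl ethers alone; hydrogen uptake is followed to avoid over-reduction.

Step 3
Reactants: 4 3,5-bis[(2-methylbut-3-en-2-yl)oxy]benzaldehyde
Product: 5 1-ethynyl-3,5-bis[(2-methylbut-3-en-2-yl)oxy]benzene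
Conditions: dimethyl (1-diazo-2-oxopropyl)phosphonate, K2CO3, MeOH, 0 °C to rt
Reagents that add atoms: dimethyl (1-diazo-2-oxopropyl)phosphonate, CC(=O)C(=[N+]=[N-])P(=O)(OC)OC
Why: Seyferth–Gilbert homologation with the Ohira–Bestmann reagent: the diazomethylphosphonate anion adds to the aldehyde, dimethyl phosphate and N2 are lost and a 1,2-shift gives the terminal alkyne; mild base at room temperature keeps the tertiary allyl ethers intact, and the alkyne is made only after the hydrogenation.

Step 4
Reactants: 6 phloroglucinol; 7 3-methylbut-2-en-1-ol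
Product: 8 5-[(3-methylbut-2-en-1-yl)oxy]benzene-1,3-diol
Conditions: PPh3, DIAD, THF, 0 °C to rt; 6 in threefold excess
Reagents that add atoms: none
Why: Mitsunobu etherification alkylates the acidic phenol on oxygen and avoids the C-alkylation that phloroglucinol shows with allylic halides and base; the excess of the cheap symmetric triol holds the reaction at the mono-ether.

Step 5
Reactants: 8 5-[(3-methylbut-2-en-1-yl)oxy]benzene-1,3-diol
Product: 9 2-iodo-5-[(3-methylbut-2-en-1-yl)oxy]benzene-1,3-diol
Conditions: I2 (1.0 equiv), NaHCO3, THF–H2O, 0 °C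
Reagents that add atoms: iodine, II
Why: Electrophilic iodination of resorcinols with I2 and hydrogencarbonate in water favours the carbon flanked by both hydroxyls (the conditions that give 2-iodoresorcinol), which in 8 is also para to the ether oxygen; the triply activated ring should consume one equivalent of iodine far faster than the trisubstituted alkene.

Step 6
Reactants: 9 2-iodo-5-[(3-methylbut-2-en-1-yl)oxy]benzene-1,3-diol
Product: 10 2-iodo-5-[(3-methylbut-2-en-1-yl)oxy]-1,3-phenylene diacetate
Conditions: Ac2O, pyridine, DMAP (cat.), CH2Cl2, 0 °C to rt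
Reagents that add atoms: acetic anhydride, CC(=O)OC(C)=O
Why: Acylation of both phenols makes the iodide less electron-rich and free of phenoxide, so that oxidative addition in step 7 is fast at room temperature, and it keeps the two oxygens equivalent.

Step 7
Reactants: 10 2-iodo-5-[(3-methylbut-2-en-1-yl)oxy]-1,3-phenylene diacetate; 5 1-ethynyl-3,5-bis[(2-methylbut-3-en-2-yl)oxy]benzene
Product: 11 2-({3,5-bis[(2-methylbut-3-en-2-yl)oxy]phenyl}ethynyl)-5-[(3-methylbut-2-en-1-yl)oxy]-1,3-phenylene diacetate
Conditions: PdCl2(PPh3)2 (cat.), CuI (cat.), Et3N, THF, rt, degassed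
Reagents that add atoms: none
Why: Sonogashira coupling of an aryl iodide with a terminal arylacetylene; at room temperature insertion of zerovalent palladium into the C–I bond should outrun ionisation of the allyl aryl ethers, and Et3N does not cleave aryl acetates.

Step 8
Reactants: 11 2-({3,5-bis[(2-methylbut-3-en-2-yl)oxy]phenyl}ethynyl)-5-[(3-methylbut-2-en-1-yl)oxy]-1,3-phenylene diacetate
Product: 13 2-{3,5-bis[(2-methylbut-3-en-2-yl)oxy]phenyl}-6-[(3-methylbut-2-en-1-yl)oxy]-1-benzofuran-4-ol, via alkynylresorcinol 12 (not isolated)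
Conditions: Cs2CO3, MeOH–DMF, 60 °C, degassed
Reagents that add atoms: none
Why: Methanolysis of both acetates frees the symmetric alkynylresorcinol 12, whose phenoxide adds to the alkyne in a base-mediated 5-endo-dig hydroalkoxylation; either hydroxyl gives the same furan and the other remains as the C4 hydroxyl, and at 60 °C without palladium the tertiary allyl ethers neither rearrange nor ionise.

Step 9
Reactants: 13 2-{3,5-bis[(2-methylbut-3-en-2-yl)oxy]phenyl}-6-[(3-methylbut-2-en-1-yl)oxy]-1-benzofuran-4-ol
Product: 14 ({2-{3,5-bis[(2-methylbut-3-en-2-yl)oxy]phenyl}-6-[(3-methylbut-2-en-1-yl)oxy]-1-benzofuran-4-yl}oxy)tri(propan-2-yl)silane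
Conditions: TIPSCl, imidazole, DMF, rt
Reagents that add atoms: triisopropylsilyl chloride, CC(C)[Si](Cl)(C(C)C)C(C)C
Why: Silylation of the only free hydroxyl; the bulky silyl ether flanks C5 in the key step and tolerates heat, amine and anhydride.

Step 10
Reactants: 14 ({2-{3,5-bis[(2-methylbut-3-en-2-yl)oxy]phenyl}-6-[(3-methylbut-2-en-1-yl)oxy]-1-benzofuran-4-yl}oxy)tri(propan-2-yl)silane
Product: 18 2-[3,5-diacetoxy-2,6-bis(3-methylbut-2-en-1-yl)phenyl]-7-(2-methylbut-3-en-2-yl)-4-{[tri(propan-2-yl)silyl]oxy}-1-benzofuran-6-yl acetate, via ring C diprenyl diphenol 15 (not isolated), via diphenol diacetate 16 (not isolated), via C7-allylated phenol 17 (not isolated)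
Conditions: PhNEt2, 130 °C, argon; then Ac2O, 195 °C (sealed tube)
Reagents that add atoms: acetic anhydride, CC(=O)OC(C)=O
Why: All three C–C bonds arise by aromatic Claisen rearrangement, in which the allyl group passes from oxygen to the ortho carbon in a concerted six-electron, chair-shaped transition state and the cyclohexadienone then enolises; this is known singly for aryl 1,1-dimethylallyl ethers and aryl prenyl ethers. Because the allyl unit is inverted each time, the tertiary ethers on O3' and O5' give CH2-bound prenyl groups at C2' and C6' at 130 °C (diphenol 15), and the primary ether on O6 gives the quaternary carbon at C7 only at 195 °C, so ring C is finished before ring A begins. No ring closes and no stereocentre forms. On ring C the oxygen meta to each migrating ether directs the shift para to itself, that is to C2' and C6', and in the first shift the neighbouring bulky tertiary ether also screens C4'. On ring A the greater double-bond character of C6–C7 over C5–C6 in a benzofuran and the silyl ether beside C5 favour C7, and since the para carbon C3a is a ring-fusion atom the dienone can only enolise. Acetic anhydride is added only for the hot stage, so that the free 3'-hydroxyl still steers the second ring C shift; it then caps each phenol as it appears (16, then 17 to 18), which blocks the abnormal Claisen pathway and the addition of the C6 hydroxyl to the new double bond. The basic solvent keeps the ortho-prenylphenols from closing to chromans.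

Step 11
Reactants: 18 2-[3,5-diacetoxy-2,6-bis(3-methylbut-2-en-1-yl)phenyl]-7-(2-methylbut-3-en-2-yl)-4-{[tri(propan-2-yl)silyl]oxy}-1-benzofuran-6-yl acetate
Product: 20 2-[3,5-dihydroxy-2,6-bis(3-methylbut-2-en-1-yl)phenyl]-7-(2-methylbut-3-en-2-yl)-1-benzofuran-4,6-diol, via target 4-O-silyl ether 19 (not isolated)
Conditions: K2CO3, MeOH–THF, 0 °C to rt, argon; then Bu4NF, THF, 0 °C; aq. NH4Cl
Reagents that add atoms: none
Why: Base methanolysis removes the three aryl acetates and fluoride then cleaves the aryl silyl ether; neither stage is acidic, so the ortho-allylphenols do not cyclise, and argon with a buffered quench protects the polyphenol from air oxidation.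

## Compound list

1 | 3,5-dihydroxybenzaldehyde | O=Cc1cc(O)cc(O)c1 | starting material
2 | 3-chloro-3-methylbut-1-yne | CC(C)(Cl)C#C | starting material
3 | 3,5-bis[(2-methylbut-3-yn-2-yl)oxy]benzaldehyde | O=Cc1cc(OC(C)(C)C#C)cc(OC(C)(C)C#C)c1 | intermediate
4 | 3,5-bis[(2-methylbut-3-en-2-yl)oxy]benzaldehyde | O=Cc1cc(OC(C)(C)C=C)cc(OC(C)(C)C=C)c1 | intermediate
5 | 1-ethynyl-3,5-bis[(2-methylbut-3-en-2-yl)oxy]benzene | C#Cc1cc(OC(C)(C)C=C)cc(OC(C)(C)C=C)c1 | intermediate
6 | phloroglucinol (benzene-1,3,5-triol) | Oc1cc(O)cc(O)c1 | starting material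
7 | 3-methylbut-2-en-1-ol | CC(C)=CCO | starting material
8 | 5-[(3-methylbut-2-en-1-yl)oxy]benzene-1,3-diol | CC(C)=CCOc1cc(O)cc(O)c1 | intermediate
9 | 2-iodo-5-[(3-methylbut-2-en-1-yl)oxy]benzene-1,3-diol | CC(C)=CCOc1cc(O)c(I)c(O)c1 | intermediate
10 | 2-iodo-5-[(3-methylbut-2-en-1-yl)oxy]-1,3-phenylene diacetate | CC(=O)Oc1cc(OCC=C(C)C)cc(OC(C)=O)c1I | intermediate
11 | 2-({3,5-bis[(2-methylbut-3-en-2-yl)oxy]phenyl}ethynyl)-5-[(3-methylbut-2-en-1-yl)oxy]-1,3-phenylene diacetate | CC(=O)Oc1cc(OCC=C(C)C)cc(OC(C)=O)c1C#Cc1cc(OC(C)(C)C=C)cc(OC(C)(C)C=C)c1 | intermediate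
12 | 2-({3,5-bis[(2-methylbut-3-en-2-yl)oxy]phenyl}ethynyl)-5-[(3-methylbut-2-en-1-yl)oxy]benzene-1,3-diol (not isolated) | Oc1cc(OCC=C(C)C)cc(O)c1C#Cc1cc(OC(C)(C)C=C)cc(OC(C)(C)C=C)c1 | intermediate
13 | 2-{3,5-bis[(2-methylbut-3-en-2-yl)oxy]phenyl}-6-[(3-methylbut-2-en-1-yl)oxy]-1-benzofuran-4-ol | C=CC(C)(C)Oc1cc(OC(C)(C)C=C)cc(-c2cc3c(O)cc(OCC=C(C)C)cc3o2)c1 | intermediate
14 | ({2-{3,5-bis[(2-methylbut-3-en-2-yl)oxy]phenyl}-6-[(3-methylbut-2-en-1-yl)oxy]-1-benzofuran-4-yl}oxy)tri(propan-2-yl)silane (Claisen precursor) | C=CC(C)(C)Oc1cc(OC(C)(C)C=C)cc(-c2cc3c(O[Si](C(C)C)(C(C)C)C(C)C)cc(OCC=C(C)C)cc3o2)c1 | intermediate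
15 | 4,6-bis(3-methylbut-2-en-1-yl)-5-{6-[(3-methylbut-2-en-1-yl)oxy]-4-{[tri(propan-2-yl)silyl]oxy}-1-benzofuran-2-yl}benzene-1,3-diol (not isolated) | CC(C)=CCOc1cc(O[Si](C(C)C)(C(C)C)C(C)C)c2cc(-c3c(CC=C(C)C)c(O)cc(O)c3CC=C(C)C)oc2c1 | intermediate
16 | 4,6-bis(3-methylbut-2-en-1-yl)-5-{6-[(3-methylbut-2-en-1-yl)oxy]-4-{[tri(propan-2-yl)silyl]oxy}-1-benzofuran-2-yl}-1,3-phenylene diacetate (not isolated) | CC(C)=CCOc1cc(O[Si](C(C)C)(C(C)C)C(C)C)c2cc(-c3c(CC=C(C)C)c(OC(C)=O)cc(OC(C)=O)c3CC=C(C)C)oc2c1 | intermediate
17 | 2-[3,5-diacetoxy-2,6-bis(3-methylbut-2-en-1-yl)phenyl]-7-(2-methylbut-3-en-2-yl)-4-{[tri(propan-2-yl)silyl]oxy}-1-benzofuran-6-ol (not isolated) | C=CC(C)(C)c1c(O)cc(O[Si](C(C)C)(C(C)C)C(C)C)c2cc(-c3c(CC=C(C)C)c(OC(C)=O)cc(OC(C)=O)c3CC=C(C)C)oc12 | intermediate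
18 | 2-[3,5-diacetoxy-2,6-bis(3-methylbut-2-en-1-yl)phenyl]-7-(2-methylbut-3-en-2-yl)-4-{[tri(propan-2-yl)silyl]oxy}-1-benzofuran-6-yl acetate (key-step product) | C=CC(C)(C)c1c(OC(C)=O)cc(O[Si](C(C)C)(C(C)C)C(C)C)c2cc(-c3c(CC=C(C)C)c(OC(C)=O)cc(OC(C)=O)c3CC=C(C)C)oc12 | intermediate
19 | 2-[3,5-dihydroxy-2,6-bis(3-methylbut-2-en-1-yl)phenyl]-7-(2-methylbut-3-en-2-yl)-4-{[tri(propan-2-yl)silyl]oxy}-1-benzofuran-6-ol (not isolated) | C=CC(C)(C)c1c(O)cc(O[Si](C(C)C)(C(C)C)C(C)C)c2cc(-c3c(CC=C(C)C)c(O)cc(O)c3CC=C(C)C)oc12 | intermediate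
20 | 2-[3,5-dihydroxy-2,6-bis(3-methylbut-2-en-1-yl)phenyl]-7-(2-methylbut-3-en-2-yl)-1-benzofuran-4,6-diol (CNP0115465.0) | C=CC(C)(C)c1c(O)cc(O)c2cc(-c3c(CC=C(C)C)c(O)cc(O)c3CC=C(C)C)oc12 | target

## Step count and least certain steps

Total: 11 steps. Longest linear sequence: 8 steps (1, 2, 3, 7, 8, 9, 10, 11; the ring A arm 4, 5, 6 joins at step 7 and is equally long).

**Step 10 (key step).** The most likely failure is regiochemical leakage on ring C: one allyl unit migrates to C4', the carbon between the two oxygens. Only the para-directing effect of the second oxygen and the bulk of its tertiary ether oppose this. Loss of the O6 prenyl group as isoprene in the hot stage is the second concern.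
The fallback moves the two ring C shifts to the aldehyde stage, where the formyl group, an acceptor meta to both ethers, adds its own preference for the flanked ortho carbons. It sets out from 4 and 10 and returns at 20.
- Heating 4 in PhNEt2 at 130 °C should give 3,5-dihydroxy-2,6-bis(3-methylbut-2-en-1-yl)benzaldehyde F1.
- Ohira–Bestmann homologation gives 5-ethynyl-4,6-bis(3-methylbut-2-en-1-yl)benzene-1,3-diol F2.
- Sonogashira coupling with 10, which may now be warmed because no tertiary allyl ether is present, gives 2-{[3,5-dihydroxy-2,6-bis(3-methylbut-2-en-1-yl)phenyl]ethynyl}-5-[(3-methylbut-2-en-1-yl)oxy]-1,3-phenylene diacetate F3.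
- Cs2CO3 in MeOH–DMF removes the acetates to 2-{[3,5-dihydroxy-2,6-bis(3-methylbut-2-en-1-yl)phenyl]ethynyl}-5-[(3-methylbut-2-en-1-yl)oxy]benzene-1,3-diol F4, which closes in the flask to 2-[3,5-dihydroxy-2,6-bis(3-methylbut-2-en-1-yl)phenyl]-6-[(3-methylbut-2-en-1-yl)oxy]-1-benzofuran-4-ol F5.
- Heating F5 with Ac2O in PhNEt2 first gives 2-[3,5-diacetoxy-2,6-bis(3-methylbut-2-en-1-yl)phenyl]-6-[(3-methylbut-2-en-1-yl)oxy]-1-benzofuran-4-yl acetate F6. At 195 °C the single remaining prenyl-ether shift, with in situ acetylation, gives 2-[3,5-diacetoxy-2,6-bis(3-methylbut-2-en-1-yl)phenyl]-7-(2-methylbut-3-en-2-yl)-1-benzofuran-4,6-diyl diacetate F7.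
- K2CO3 in MeOH converts F7 into 20.

**Step 5.** Iodine may enter at C4, between a hydroxyl and the ether oxygen, instead of between the two hydroxyls, because all three ring carbons are triply activated. Electrophilic attack on the prenyl double bond is a lesser risk.
The fallback replaces electrophilic substitution by directed ortho-metalation. It sets out from 8 and returns at 9.
- MOMCl and i-Pr2NEt give 1,3-bis(methoxymethoxy)-5-[(3-methylbut-2-en-1-yl)oxy]benzene F8.
- n-BuLi in THF at 0 °C lithiates the carbon between the two acetal oxygens, and I2 gives 2-iodo-1,3-bis(methoxymethoxy)-5-[(3-methylbut-2-en-1-yl)oxy]benzene F9.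
- Dilute HCl in MeOH at room temperature removes the acetals to 9. The aryl iodide and the primary prenyl ether should tolerate this at that stage.

**Step 7.** If the hindered iodide inserts slowly, zerovalent palladium can ionise the tertiary allyl aryl ethers, leading to branched-to-linear isomerisation or loss of the allyl group. Oxidative dimerisation of 5 is a lesser risk.
The fallback takes the tertiary ethers out of the palladium step. It sets out from 1, 9 and 2 and returns at 14.
- Ohira–Bestmann homologation of 1 gives 5-ethynylbenzene-1,3-diol F10.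
- One equivalent of TIPSCl with imidazole converts 9 into 2-iodo-5-[(3-methylbut-2-en-1-yl)oxy]-3-{[tri(propan-2-yl)silyl]oxy}phenol F11.
- PdCl2(PPh3)2, CuI and Et3N in DMF at 60 °C couple F10 and F11 to 5-({2-hydroxy-4-[(3-methylbut-2-en-1-yl)oxy]-6-{[tri(propan-2-yl)silyl]oxy}phenyl}ethynyl)benzene-1,3-diol F12, which cyclises in the flask to 5-{6-[(3-methylbut-2-en-1-yl)oxy]-4-{[tri(propan-2-yl)silyl]oxy}-1-benzofuran-2-yl}benzene-1,3-diol F13.
- Copper-catalysed propargylation of both hydroxyls with a slight excess over two equivalents of 2 (DBU, CuCl2·2H2O) gives ({2-{3,5-bis[(2-methylbut-3-yn-2-yl)oxy]phenyl}-6-[(3-methylbut-2-en-1-yl)oxy]-1-benzofuran-4-yl}oxy)tri(propan-2-yl)silane F14.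
- Semi-hydrogenation over Pd/CaCO3 poisoned with Pb(OAc)2 gives 14.

**Step 4.** Over-alkylation to di- and tri-ethers and C-alkylation of the ambident triol can erode the mono-ether, since nothing but stoichiometry distinguishes the three hydroxyls.
The fallback uses a removable ester to differentiate them. It sets out from 7 and returns at 8.
- Mitsunobu reaction of 7 with commercial methyl 2,4,6-trihydroxybenzoate F15 should alkylate only the 4-hydroxyl, because the 2- and 6-hydroxyls are tied to the ester by hydrogen bonds, giving methyl 2,6-dihydroxy-4-[(3-methylbut-2-en-1-yl)oxy]benzoate F16.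
- Refluxing aqueous KOH in MeOH followed by acidification gives 2,6-dihydroxy-4-[(3-methylbut-2-en-1-yl)oxy]benzoic acid F17, which decarboxylates on gentle warming to 8.

## Further compounds

F1 | step 10 | 3,5-dihydroxy-2,6-bis(3-methylbut-2-en-1-yl)benzaldehyde | O=Cc1c(CC=C(C)C)c(O)cc(O)c1CC=C(C)C
F2 | step 10 | 5-ethynyl-4,6-bis(3-methylbut-2-en-1-yl)benzene-1,3-diol | C#Cc1c(CC=C(C)C)c(O)cc(O)c1CC=C(C)C
F3 | step 10 | 2-{[3,5-dihydroxy-2,6-bis(3-methylbut-2-en-1-yl)phenyl]ethynyl}-5-[(3-methylbut-2-en-1-yl)oxy]-1,3-phenylene diacetate | CC(=O)Oc1cc(OCC=C(C)C)cc(OC(C)=O)c1C#Cc1c(CC=C(C)C)c(O)cc(O)c1CC=C(C)C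
F4 | step 10 | 2-{[3,5-dihydroxy-2,6-bis(3-methylbut-2-en-1-yl)phenyl]ethynyl}-5-[(3-methylbut-2-en-1-yl)oxy]benzene-1,3-diol | Oc1cc(OCC=C(C)C)cc(O)c1C#Cc1c(CC=C(C)C)c(O)cc(O)c1CC=C(C)C
F5 | step 10 | 2-[3,5-dihydroxy-2,6-bis(3-methylbut-2-en-1-yl)phenyl]-6-[(3-methylbut-2-en-1-yl)oxy]-1-benzofuran-4-ol | CC(C)=CCOc1cc(O)c2cc(-c3c(CC=C(C)C)c(O)cc(O)c3CC=C(C)C)oc2c1
F6 | step 10 | 2-[3,5-diacetoxy-2,6-bis(3-methylbut-2-en-1-yl)phenyl]-6-[(3-methylbut-2-en-1-yl)oxy]-1-benzofuran-4-yl acetate | CC(C)=CCOc1cc(OC(C)=O)c2cc(-c3c(CC=C(C)C)c(OC(C)=O)cc(OC(C)=O)c3CC=C(C)C)oc2c1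
F7 | step 10 | 2-[3,5-diacetoxy-2,6-bis(3-methylbut-2-en-1-yl)phenyl]-7-(2-methylbut-3-en-2-yl)-1-benzofuran-4,6-diyl diacetate | C=CC(C)(C)c1c(OC(C)=O)cc(OC(C)=O)c2cc(-c3c(CC=C(C)C)c(OC(C)=O)cc(OC(C)=O)c3CC=C(C)C)oc12
F8 | step 5 | 1,3-bis(methoxymethoxy)-5-[(3-methylbut-2-en-1-yl)oxy]benzene | COCOc1cc(OCC=C(C)C)cc(OCOC)c1
F9 | step 5 | 2-iodo-1,3-bis(methoxymethoxy)-5-[(3-methylbut-2-en-1-yl)oxy]benzene | COCOc1cc(OCC=C(C)C)cc(OCOC)c1I
F10 | step 7 | 5-ethynylbenzene-1,3-diol | C#Cc1cc(O)cc(O)c1
F11 | step 7 | 2-iodo-5-[(3-methylbut-2-en-1-yl)oxy]-3-{[tri(propan-2-yl)silyl]oxy}phenol | CC(C)=CCOc1cc(O)c(I)c(O[Si](C(C)C)(C(C)C)C(C)C)c1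
F12 | step 7 | 5-({2-hydroxy-4-[(3-methylbut-2-en-1-yl)oxy]-6-{[tri(propan-2-yl)silyl]oxy}phenyl}ethynyl)benzene-1,3-diol | CC(C)=CCOc1cc(O)c(C#Cc2cc(O)cc(O)c2)c(O[Si](C(C)C)(C(C)C)C(C)C)c1
F13 | step 7 | 5-{6-[(3-methylbut-2-en-1-yl)oxy]-4-{[tri(propan-2-yl)silyl]oxy}-1-benzofuran-2-yl}benzene-1,3-diol | CC(C)=CCOc1cc(O[Si](C(C)C)(C(C)C)C(C)C)c2cc(-c3cc(O)cc(O)c3)oc2c1
F14 | step 7 | ({2-{3,5-bis[(2-methylbut-3-yn-2-yl)oxy]phenyl}-6-[(3-methylbut-2-en-1-yl)oxy]-1-benzofuran-4-yl}oxy)tri(propan-2-yl)silane | C#CC(C)(C)Oc1cc(OC(C)(C)C#C)cc(-c2cc3c(O[Si](C(C)C)(C(C)C)C(C)C)cc(OCC=C(C)C)cc3o2)c1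
F15 | step 4 | methyl 2,4,6-trihydroxybenzoate | COC(=O)c1c(O)cc(O)cc1O
F16 | step 4 | methyl 2,6-dihydroxy-4-[(3-methylbut-2-en-1-yl)oxy]benzoate | COC(=O)c1c(O)cc(OCC=C(C)C)cc1O
F17 | step 4 | 2,6-dihydroxy-4-[(3-methylbut-2-en-1-yl)oxy]benzoic acid | OC(=O)c1c(O)cc(OCC=C(C)C)cc1O
A1 | alternative 1 | 7-(2-methylbut-3-en-2-yl)-1-benzofuran-4,6-diol | C=CC(C)(C)c1c(O)cc(O)c2ccoc12
A2 | alternative 1 | methyl 2-(4,4-dimethyl-2-oxohex-5-en-3-yl)furan-3-carboxylate | COC(=O)c1ccoc1C(C(C)=O)C(C)(C)C=C
A3 | alternative 2 | ({2-[3,5-bis(methoxymethoxy)-2,6-bis(3-methylbut-2-en-1-yl)phenyl]-4-(methoxymethoxy)-1-benzofuran-6-yl}oxy)tri(propan-2-yl)silane | COCOc1cc(O[Si](C(C)C)(C(C)C)C(C)C)cc2oc(-c3c(CC=C(C)C)c(OCOC)cc(OCOC)c3CC=C(C)C)cc12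
A4 | alternative 2 | 1-[3,5-bis(methoxymethoxy)-2,6-bis(3-methylbut-2-en-1-yl)phenyl]ethan-1-one | CC(=O)c1c(CC=C(C)C)c(OCOC)cc(OCOC)c1CC=C(C)C
A5 | alternative 2 | 1-bromo-2-iodo-3-(methoxymethoxy)-5-{[tri(propan-2-yl)silyl]oxy}benzene | COCOc1cc(O[Si](C(C)C)(C(C)C)C(C)C)cc(Br)c1I
A6 | alternative 3 | 5-[4,6-bis(methoxymethoxy)-7-(2-methylbut-3-en-2-yl)-1-benzofuran-2-yl]-4,6-bis(3-methylbut-2-en-1-yl)benzene-1,3-diol | C=CC(C)(C)c1c(OCOC)cc(OCOC)c2cc(-c3c(CC=C(C)C)c(O)cc(O)c3CC=C(C)C)oc12
A7 | alternative 3 | 1-[4,6-bis(methoxymethoxy)-7-(2-methylbut-3-en-2-yl)-1-benzofuran-2-yl]-9-methyl-2-(3-methylbut-2-en-1-yl)dec-8-ene-1,3,5-trione | C=CC(C)(C)c1c(OCOC)cc(OCOC)c2cc(C(=O)C(CC=C(C)C)C(=O)CC(=O)CCC=C(C)C)oc12
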